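The route rests on disconnecting the oxolane at O1–C2 together with the C2–C4' bond to the dienyl chain. The feature used is oxolane C2: bonded to O1 and to side-chain carbon C4', trans to the C5 methyl, and flanked by the C3 carbinol, where a ketone remains after a diazoketone-derived oxonium ylide rearranges. In one operation a copper carbenoid closes the ring and moves the allyl group from oxygen to C2 by [2,3] shift, setting the 2,5-trans relationship. Its precursor is an open-chain diazomethyl ketone carrying an allyl ether on a purchased (S)-carbinol carbon. The allyl group is later cut back to an enal and joined to a chloroisochromenone phosphonate.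

Key step: step 4

Remark: the diene carbons are numbered C1' to C4' from the isochromenone, so C4' is bonded to oxolane C2. The target is read as (2S,3R,5S), with the C2 side chain trans to both the C5 methyl and the C3 hydroxyl, and the diene as (1E,3E). The stereodescriptors of diazoketone 7 and ketone 9 agree with this reading.

Step 1
Reactants: 1 ethyl (S)-3-hydroxybutanoate; 2 allyl 2,2,2-trichloroacetimidate
Product: 3 ethyl (S)-3-(allyloxy)butanoate
Conditions: TfOH (cat.), cyclohexane/CH2Cl2 2:1, rt
Reagents that add atoms: none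
Why: Acid-catalysed O-alkylation with a trichloroacetimidate allylates the hydroxyl without base, so the β-hydroxy ester should neither eliminate nor undergo retro-aldol cleavage, and the untouched stereocentre stays (S).

Step 2
Reactants: 3 ethyl (S)-3-(allyloxy)butanoate
Product: 4 (S)-3-(allyloxy)butanoic acid
Conditions: LiOH·H2O, THF/H2O 3:1, 0 °C → rt; then 1 M HCl to pH 3
Reagents that add atoms: lithium hydroxide, [Li+].[OH-]
Why: Ester saponification under mild conditions; the β-allyloxy group is a poor leaving group, so loss of allyl alcohol by E1cB elimination is not expected.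

Step 3
Reactants: 4 (S)-3-(allyloxy)butanoic acid; 5 trimethylsilyldiazomethane
Product: 7 (S)-4-(allyloxy)-1-diazopentan-2-one, via isobutyl carbonic mixed anhydride 6 (not isolated)
Conditions: i-BuOCOCl, Et3N, THF, −15 °C; then Me3SiCHN2 (2 M in hexanes), MeCN, 0 °C → rt
Reagents that add atoms: none
Why: Mixed-anhydride activation followed by C-acylation of the silyl diazomethane (Arndt–Eistert-type diazoketone synthesis), the silyl group leaving with the carbonate; no stereocentre is involved.

Step 4
Reactants: 7 (S)-4-(allyloxy)-1-diazopentan-2-one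
Product: 9 (2S,5S)-2-allyl-5-methyloxolan-3-one, via cyclic allyloxonium ylide 8 (not isolated)
Conditions: Cu(acac)2 (5 mol%), THF, reflux, 7 added slowly at high dilution
Reagents that add atoms: none
Why: Cu(acac)2 removes dinitrogen from 7 to give an electrophilic copper carbenoid at the future C2, the ether oxygen (fifth atom along the chain from that carbon) adds to it to form O1–C2 and ylide 8, and the allyl group then moves from oxygen to the ylide carbon by a concerted suprafacial [2,3]-sigmatropic shift with allylic transposition, forming C2–C4'. The closest known reaction type is the copper-catalysed tandem oxonium ylide formation and [2,3] rearrangement of allyl ethers of β-hydroxy diazoketones to 2-allyloxolan-3-ones. The oxolane closes in a 5-exo sense, an oxygen lone pair attacking the carbenoid carbon while the metal stays outside the new ring. The one new stereocentre, C2, is controlled by the C5 methyl: in 8 the allyl group on oxygen prefers the face away from that methyl, and the suprafacial shift delivers it to C2 on the same face, which should give (2S) with allyl and methyl trans. The step needs 2,5-trans diastereoselectivity, secured by this relay from C5, and chemoselectivity for ylide formation over C–H insertion, [1,2] shift and carbene dimerisation, secured by the weakly electrophilic acetylacetonate carbenoid, the favourable five-membered ylide and slow addition of 7.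

Step 5
Reactants: 9 (2S,5S)-2-allyl-5-methyloxolan-3-one
Product: 10 (2S,3S,5S)-2-allyl-5-methyloxolan-3-ol
Conditions: LiBH(s-Bu)3, THF, −78 °C; aq. NH4Cl
Reagents that add atoms: none
Why: Bulky-hydride ketone reduction; the hydride should approach C3 from the face opposite the adjacent C2 allyl group, setting C3 as (S) with hydroxyl and allyl cis.

Step 6
Reactants: 10 (2S,3S,5S)-2-allyl-5-methyloxolan-3-ol
Product: 11 (2S,3R,5S)-2-allyl-5-methyloxolan-3-yl 4-nitrobenzoate
Conditions: 4-O2NC6H4CO2H, PPh3, DIAD, THF, 0 °C → rt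
Reagents that add atoms: 4-nitrobenzoic acid, OC(=O)c1ccc(cc1)[N+](=O)[O-]
Why: Mitsunobu reaction; the phosphorus-activated C3 oxygen is displaced by the carboxylate in an SN2 step from the face anti to the allyl group, inverting C3 to (R).

Step 7
Reactants: 11 (2S,3R,5S)-2-allyl-5-methyloxolan-3-yl 4-nitrobenzoate
Product: 12 (2S,3R,5S)-2-allyl-5-methyloxolan-3-ol
Conditions: K2CO3, MeOH, rt
Reagents that add atoms: none
Why: Base-catalysed transesterification removes the electron-poor aroyl group; nothing else in 11 is base-sensitive and no stereocentre is touched.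

Step 8
Reactants: 12 (2S,3R,5S)-2-allyl-5-methyloxolan-3-ol
Product: 13 tert-butyl{[(2S,3R,5S)-2-allyl-5-methyloxolan-3-yl]oxy}dimethylsilane
Conditions: TBSCl, imidazole, DMF, rt
Reagents that add atoms: tert-butyldimethylsilyl chloride, CC(C)(C)[Si](C)(C)Cl
Why: Standard silylation of a secondary alcohol masks the hydroxyl for the oxidative and basic steps ahead and allows a single fluoride deprotection at the end.

Step 9
Reactants: 13 tert-butyl{[(2S,3R,5S)-2-allyl-5-methyloxolan-3-yl]oxy}dimethylsilane
Product: 14 tert-butyldimethyl{[(2S,3R,5S)-5-methyl-2-[(E)-prop-1-en-1-yl]oxolan-3-yl]oxy}silane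
Conditions: RuHCl(CO)(PPh3)3 (5 mol%), PhMe, 80 °C
Reagents that add atoms: none
Why: Metal hydride-catalysed alkene isomerisation (hydrometalation then β-hydride elimination) should move the terminal double bond one position inward and stop there, since further migration needs insertion at the hindered C2; mainly the E isomer is expected, and any Z isomer is cleaved to the same aldehyde in step 10.

Step 10
Reactants: 14 tert-butyldimethyl{[(2S,3R,5S)-5-methyl-2-[(E)-prop-1-en-1-yl]oxolan-3-yl]oxy}silane
Product: 17 (E)-3-{(2S,3R,5S)-3-[(tert-butyldimethylsilyl)oxy]-5-methyloxolan-2-yl}prop-2-enal, via ozonide 15 (not isolated), via silyloxy oxolane-2-carbaldehyde 16 (not isolated)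
Conditions: O3, CH2Cl2, −78 °C; PPh3, −78 °C → rt; solvent exchanged for PhMe (removes MeCHO); Ph3P=CHCHO, 60 °C
Reagents that add atoms: (triphenylphosphoranylidene)acetaldehyde, O=CC=P(c1ccccc1)(c1ccccc1)c1ccccc1
Why: Ozonolysis with reductive work-up followed by Wittig reaction of the crude aldehyde with a stabilised ylide should give the E enal; the neutral conditions should leave the epimerisable C2 centre, already in its favoured 2,3-trans arrangement, unchanged.

Step 11
Reactants: 18 methyl orsellinate (methyl 2,4-dihydroxy-6-methylbenzoate)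
Product: 19 methyl 3-chloro-4,6-dihydroxy-2-methylbenzoate
Conditions: SO2Cl2 (1.05 equiv), Et2O, 0 °C
Reagents that add atoms: sulfuryl chloride, O=S(=O)(Cl)Cl
Why: Electrophilic aromatic chlorination; the position ortho to the free hydroxyl, para to the ester-chelated hydroxyl and next to the methyl group should react first, the site between the two hydroxyls being more hindered.

Step 12
Reactants: 19 methyl 3-chloro-4,6-dihydroxy-2-methylbenzoate
Product: 20 methyl 3-chloro-4,6-bis(methoxymethoxy)-2-methylbenzoate
Conditions: NaH, MOMCl, DMF, 0 °C → rt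
Reagents that add atoms: chloromethyl methyl ether, COCCl
Why: Williamson etherification of both phenoxides gives base-stable acetal protection for the benzylic metalation.

Step 13
Reactants: 20 methyl 3-chloro-4,6-bis(methoxymethoxy)-2-methylbenzoate
Product: 22 methyl 3-chloro-2-(3-chloro-2-oxopropyl)-4,6-bis(methoxymethoxy)benzoate, via benzylic lithium compound 21 (not isolated)
Conditions: LiN(i-Pr)2 (1.2 equiv), THF, −78 °C; then ClCH2C(O)N(OMe)Me, −78 °C; AcOH quench
Reagents that add atoms: 2-chloro-N-methoxy-N-methylacetamide, CON(C)C(=O)CCl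
Why: Lateral lithiation of the ortho-toluate gives an ester-stabilised benzylic anion that is acylated by the N-methoxy-N-methylamide, which stops at the ketone stage and releases the acidic ketone only on work-up.

Step 14
Reactants: 22 methyl 3-chloro-2-(3-chloro-2-oxopropyl)-4,6-bis(methoxymethoxy)benzoate
Product: 24 5-chloro-3-(chloromethyl)-6,8-dihydroxy-1H-isochromen-1-one, via dihydroxy keto ester 23 (not isolated)
Conditions: 3 M HCl in MeOH, 40 °C; evaporate; TsOH·H2O (cat.), PhMe, 100 °C
Reagents that add atoms: none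
Why: Acetal methanolysis (formaldehyde leaves as volatile dimethoxymethane, away from the electron-rich ring) followed by acid-catalysed enol lactonisation of the ortho-(2-oxoalkyl)benzoate closes the isochromenone; acid is used because base would favour Claisen closure to a naphthalenediol.

Step 15
Reactants: 24 5-chloro-3-(chloromethyl)-6,8-dihydroxy-1H-isochromen-1-one
Product: 25 6,8-bis[(tert-butyldimethylsilyl)oxy]-5-chloro-3-(chloromethyl)-1H-isochromen-1-one
Conditions: TBSOTf, 2,6-lutidine, CH2Cl2, 0 °C → rt
Reagents that add atoms: tert-butyldimethylsilyl trifluoromethanesulfonate, CC(C)(C)[Si](C)(C)OS(=O)(=O)C(F)(F)F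
Why: Phenol silylation with a silyl triflate and a hindered pyridine base, which is reactive enough for the chelated C8 hydroxyl and cannot alkylate at the chloromethyl group.

Step 16
Reactants: 25 6,8-bis[(tert-butyldimethylsilyl)oxy]-5-chloro-3-(chloromethyl)-1H-isochromen-1-one
Product: 26 diethyl ({6,8-bis[(tert-butyldimethylsilyl)oxy]-5-chloro-1-oxo-1H-isochromen-3-yl}methyl)phosphonate
Conditions: P(OEt)3 (neat), 130 °C
Reagents that add atoms: triethyl phosphite, CCOP(OCC)OCC
Why: Michaelis–Arbuzov reaction of a primary allylic-type chloride; the ring was closed first so that no α-haloketone is present to divert into a Perkow product.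

Step 17
Reactants: 26 diethyl ({6,8-bis[(tert-butyldimethylsilyl)oxy]-5-chloro-1-oxo-1H-isochromen-3-yl}methyl)phosphonate; 17 (E)-3-{(2S,3R,5S)-3-[(tert-butyldimethylsilyl)oxy]-5-methyloxolan-2-yl}prop-2-enal
Product: 28 6,8-bis[(tert-butyldimethylsilyl)oxy]-3-[(1E,3E)-4-{(2S,3R,5S)-3-[(tert-butyldimethylsilyl)oxy]-5-methyloxolan-2-yl}buta-1,3-dien-1-yl]-5-chloro-1H-isochromen-1-one, via sodium phosphonate carbanion 27 (not isolated)
Conditions: 26 (1.2 equiv), NaN(SiMe3)2 (1.1 equiv), THF, −78 °C; then 17, −78 → 0 °C
Reagents that add atoms: none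
Why: Horner–Wadsworth–Emmons olefination; the conjugation-stabilised carbanion adds reversibly to the enal and loses phosphate to give the thermodynamically favoured E alkene, so the (1E,3E)-diene should result, and the slight deficit of base guards against deprotonation of the enal at oxolane C2.

Step 18
Reactants: 28 6,8-bis[(tert-butyldimethylsilyl)oxy]-3-[(1E,3E)-4-{(2S,3R,5S)-3-[(tert-butyldimethylsilyl)oxy]-5-methyloxolan-2-yl}buta-1,3-dien-1-yl]-5-chloro-1H-isochromen-1-one
Product: 29 5-chloro-6,8-dihydroxy-3-[(1E,3E)-4-[(2S,3R,5S)-3-hydroxy-5-methyloxolan-2-yl]buta-1,3-dien-1-yl]-1H-isochromen-1-one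
Conditions: HF·pyridine, pyridine/THF, 0 °C → rt
Reagents that add atoms: none
Why: Fluoride-mediated cleavage of two aryl and one alkyl silyl ether in one buffered operation, under which the lactone, the diene and the allylic ring ether should be stable.

Compound list
1 | ethyl (S)-3-hydroxybutanoate | C[C@H](O)CC(=O)OCC | starting material
2 | allyl 2,2,2-trichloroacetimidate | C=CCOC(=N)C(Cl)(Cl)Cl | starting material
3 | ethyl (S)-3-(allyloxy)butanoate | C[C@H](OCC=C)CC(=O)OCC | intermediate
4 | (S)-3-(allyloxy)butanoic acid | C[C@H](OCC=C)CC(=O)O | intermediate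
5 | trimethylsilyldiazomethane | C[Si](C)(C)C=[N+]=[N-] | starting material
6 | (S)-3-(allyloxy)butanoic isobutyl carbonic anhydride (not isolated) | C[C@H](OCC=C)CC(=O)OC(=O)OCC(C)C | intermediate
7 | (S)-4-(allyloxy)-1-diazopentan-2-one | C[C@@H](CC(=O)C=[N+]=[N-])OCC=C | intermediate
8 | (5S)-1-allyl-5-methyl-3-oxooxolan-1-ium-2-ide (cyclic allyloxonium ylide, not isolated) | C[C@H]1CC(=O)[CH-][O+]1CC=C | intermediate
9 | (2S,5S)-2-allyl-5-methyloxolan-3-one (2,5-trans) | C[C@H]1CC(=O)[C@H](CC=C)O1 | intermediate
10 | (2S,3S,5S)-2-allyl-5-methyloxolan-3-ol (2,3-cis) | C[C@H]1C[C@H](O)[C@H](CC=C)O1 | intermediate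
11 | (2S,3R,5S)-2-allyl-5-methyloxolan-3-yl 4-nitrobenzoate | C[C@H]1C[C@@H](OC(=O)c2ccc(cc2)[N+](=O)[O-])[C@H](CC=C)O1 | intermediate
12 | (2S,3R,5S)-2-allyl-5-methyloxolan-3-ol (2,3-trans) | C[C@H]1C[C@@H](O)[C@H](CC=C)O1 | intermediate
13 | tert-butyl{[(2S,3R,5S)-2-allyl-5-methyloxolan-3-yl]oxy}dimethylsilane | C[C@H]1C[C@@H](O[Si](C)(C)C(C)(C)C)[C@H](CC=C)O1 | intermediate
14 | tert-butyldimethyl{[(2S,3R,5S)-5-methyl-2-[(E)-prop-1-en-1-yl]oxolan-3-yl]oxy}silane | C[C@H]1C[C@@H](O[Si](C)(C)C(C)(C)C)[C@H](/C=C/C)O1 | intermediate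
15 | tert-butyldimethyl{[(2R,3R,5S)-5-methyl-2-(5-methyl-1,2,4-trioxolan-3-yl)oxolan-3-yl]oxy}silane (ozonide, not isolated) | C[C@H]1C[C@@H](O[Si](C)(C)C(C)(C)C)[C@H](C2OOC(C)O2)O1 | intermediate
16 | (2R,3R,5S)-3-[(tert-butyldimethylsilyl)oxy]-5-methyloxolane-2-carbaldehyde (not isolated) | C[C@H]1C[C@@H](O[Si](C)(C)C(C)(C)C)[C@H](C=O)O1 | intermediate
17 | (E)-3-{(2S,3R,5S)-3-[(tert-butyldimethylsilyl)oxy]-5-methyloxolan-2-yl}prop-2-enal | C[C@H]1C[C@@H](O[Si](C)(C)C(C)(C)C)[C@H](/C=C/C=O)O1 | intermediate
18 | methyl orsellinate (methyl 2,4-dihydroxy-6-methylbenzoate) | COC(=O)c1c(C)cc(O)cc1O | starting material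
19 | methyl 3-chloro-4,6-dihydroxy-2-methylbenzoate | COC(=O)c1c(C)c(Cl)c(O)cc1O | intermediate
20 | methyl 3-chloro-4,6-bis(methoxymethoxy)-2-methylbenzoate | COC(=O)c1c(C)c(Cl)c(OCOC)cc1OCOC | intermediate
21 | methyl 3-chloro-2-(lithiomethyl)-4,6-bis(methoxymethoxy)benzoate (not isolated) | [Li]Cc1c(Cl)c(OCOC)cc(OCOC)c1C(=O)OC | intermediate
22 | methyl 3-chloro-2-(3-chloro-2-oxopropyl)-4,6-bis(methoxymethoxy)benzoate | COC(=O)c1c(CC(=O)CCl)c(Cl)c(OCOC)cc1OCOC | intermediate
23 | methyl 3-chloro-2-(3-chloro-2-oxopropyl)-4,6-dihydroxybenzoate (not isolated) | COC(=O)c1c(CC(=O)CCl)c(Cl)c(O)cc1O | intermediate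
24 | 5-chloro-3-(chloromethyl)-6,8-dihydroxy-1H-isochromen-1-one | ClCc1cc2c(Cl)c(O)cc(O)c2c(=O)o1 | intermediate
25 | 6,8-bis[(tert-butyldimethylsilyl)oxy]-5-chloro-3-(chloromethyl)-1H-isochromen-1-one | ClCc1cc2c(Cl)c(O[Si](C)(C)C(C)(C)C)cc(O[Si](C)(C)C(C)(C)C)c2c(=O)o1 | intermediate
26 | diethyl ({6,8-bis[(tert-butyldimethylsilyl)oxy]-5-chloro-1-oxo-1H-isochromen-3-yl}methyl)phosphonate | CCOP(=O)(OCC)Cc1cc2c(Cl)c(O[Si](C)(C)C(C)(C)C)cc(O[Si](C)(C)C(C)(C)C)c2c(=O)o1 | intermediate
27 | sodium salt of the α-carbanion of phosphonate 26 (not isolated) | [Na+].CCOP(=O)(OCC)[CH-]c1cc2c(Cl)c(O[Si](C)(C)C(C)(C)C)cc(O[Si](C)(C)C(C)(C)C)c2c(=O)o1 | intermediate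
28 | 6,8-bis[(tert-butyldimethylsilyl)oxy]-3-[(1E,3E)-4-{(2S,3R,5S)-3-[(tert-butyldimethylsilyl)oxy]-5-methyloxolan-2-yl}buta-1,3-dien-1-yl]-5-chloro-1H-isochromen-1-one | C[C@H]1C[C@@H](O[Si](C)(C)C(C)(C)C)[C@H](/C=C/C=C/c2cc3c(Cl)c(O[Si](C)(C)C(C)(C)C)cc(O[Si](C)(C)C(C)(C)C)c3c(=O)o2)O1 | intermediate
29 | 5-chloro-6,8-dihydroxy-3-[(1E,3E)-4-[(2S,3R,5S)-3-hydroxy-5-methyloxolan-2-yl]buta-1,3-dien-1-yl]-1H-isochromen-1-one | C[C@H]1C[C@@H](O)[C@H](/C=C/C=C/c2cc3c(Cl)c(O)cc(O)c3c(=O)o2)O1 | target

Total step count: 18 (steps 1–10 build the oxolane enal, steps 11–16 the isochromenone phosphonate, steps 17–18 join and deprotect).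
Longest linear sequence: 12 steps (steps 1–10, 17 and 18).

Steps most likely to fail

Step 4. The carbenoid may be diverted into C–H insertion next to the ether oxygen, [1,2] shift or dimerisation before the ylide rearranges, and the diazoketone may be lost on handling. The fallback sets out from 3 and comes back at 9, and avoids the diazo compound. Ester 3 would be reduced with i-Bu2AlH in CH2Cl2 at −78 °C to (S)-3-(allyloxy)butanal F1. Homologation with the Ohira–Bestmann reagent (K2CO3, MeOH) would give (S)-4-(allyloxy)pent-1-yne F2. Oxidation of the terminal alkyne of F2 with 8-methylquinoline N-oxide under Ph3PAuNTf2 catalysis is a known route to an α-oxo gold carbenoid at the terminal carbon. A tethered allyl ether traps such a carbenoid as the oxonium ylide, which rearranges by [2,3] shift to the 2-allyloxolan-3-one, here 9.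

Step 13. The benzylic anion may deprotonate the α-chloro amide or displace its chloride in place of adding to the carbonyl group. The fallback sets out from 20 and comes back at 24, and introduces the halogen only after the ring is closed. Lithiated 20 would be acylated with 2-[(tert-butyldimethylsilyl)oxy]-N-methoxy-N-methylacetamide to give methyl 2-{3-[(tert-butyldimethylsilyl)oxy]-2-oxopropyl}-3-chloro-4,6-bis(methoxymethoxy)benzoate F3. HCl in MeOH would remove the acetals and the silyl ether to give methyl 3-chloro-4,6-dihydroxy-2-(3-hydroxy-2-oxopropyl)benzoate F4. TsOH·H2O in hot toluene would lactonise F4 to 5-chloro-6,8-dihydroxy-3-(hydroxymethyl)-1H-isochromen-1-one F5. Appel chlorination (PPh3, CCl4), which leaves phenols untouched, would convert the primary alcohol of F5 into chloride 24.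

Step 17. The strongly delocalised carbanion may add sluggishly, and the amide base may attack the aryl silyl ethers or remove the proton at oxolane C2 of the enal. The fallback sets out from 25 and 17 and comes back at 28, and replaces the metal phosphonate by a neutral ylide. Chloride 25 would be heated with PPh3 in toluene to give ({6,8-bis[(tert-butyldimethylsilyl)oxy]-5-chloro-1-oxo-1H-isochromen-3-yl}methyl)triphenylphosphonium chloride F6. Its conjugation-stabilised ylide, formed with DBU in CH2Cl2, would undergo Wittig reaction with enal 17 to give 28 together with its (1Z,3E) isomer, 6,8-bis[(tert-butyldimethylsilyl)oxy]-3-[(1Z,3E)-4-{(2S,3R,5S)-3-[(tert-butyldimethylsilyl)oxy]-5-methyloxolan-2-yl}buta-1,3-dien-1-yl]-5-chloro-1H-isochromen-1-one F7. A catalytic amount of iodine in CH2Cl2 in daylight would equilibrate F7 to the all-E diene 28.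

Further compounds
F1 | step 4 | (S)-3-(allyloxy)butanal | C[C@H](OCC=C)CC=O
F2 | step 4 | (S)-4-(allyloxy)pent-1-yne | C[C@H](OCC=C)CC#C
F3 | step 13 | methyl 2-{3-[(tert-butyldimethylsilyl)oxy]-2-oxopropyl}-3-chloro-4,6-bis(methoxymethoxy)benzoate | COC(=O)c1c(CC(=O)CO[Si](C)(C)C(C)(C)C)c(Cl)c(OCOC)cc1OCOC
F4 | step 13 | methyl 3-chloro-4,6-dihydroxy-2-(3-hydroxy-2-oxopropyl)benzoate | COC(=O)c1c(CC(=O)CO)c(Cl)c(O)cc1O
F5 | step 13 | 5-chloro-6,8-dihydroxy-3-(hydroxymethyl)-1H-isochromen-1-one | OCc1cc2c(Cl)c(O)cc(O)c2c(=O)o1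
F6 | step 17 | ({6,8-bis[(tert-butyldimethylsilyl)oxy]-5-chloro-1-oxo-1H-isochromen-3-yl}methyl)triphenylphosphonium chloride | [Cl-].O=c1oc(C[P+](c2ccccc2)(c2ccccc2)c2ccccc2)cc2c(Cl)c(O[Si](C)(C)C(C)(C)C)cc(O[Si](C)(C)C(C)(C)C)c12
F7 | step 17 | 6,8-bis[(tert-butyldimethylsilyl)oxy]-3-[(1Z,3E)-4-{(2S,3R,5S)-3-[(tert-butyldimethylsilyl)oxy]-5-methyloxolan-2-yl}buta-1,3-dien-1-yl]-5-chloro-1H-isochromen-1-one | C[C@H]1C[C@@H](O[Si](C)(C)C(C)(C)C)[C@H](/C=C/C=C\c2cc3c(Cl)c(O[Si](C)(C)C(C)(C)C)cc(O[Si](C)(C)C(C)(C)C)c3c(=O)o2)O1
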